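**Strategy**

Ring A, numbered from the chain-bearing C1 (C2 OH, C3 aroyl, C4 OH, C5 butenyl, C6 OMe), carries its oxygens on alternate carbons, the pattern that a siloxyalkyne and a 3-alkoxycyclobutenone assemble. Ring A is therefore built onto the limonene-derived chain C7–C12 instead of alkylating a crowded arene. Heating the siloxyalkyne with the cyclobutenone forms the bonds C1–C6, C2–C3 and C5–C6 in one operation. It gives a phenol with three differentiated oxygens: free OH (C6), silyl ether (C2) and a fluoride-labile 2-(trimethylsilyl)ethyl ether (C4), so the endgame needs no boron or aluminium halide. The C8 stereocentre comes from (R)-limonene and is never touched.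

Key step: step 8

Remark 1 (starting material): commercial (+)-limonene 1,2-oxide (cis/trans mixture, derived from (R)-limonene) is taken as the chiral-pool material; both epoxide epimers converge in step 1.

Remark 2 (atom provenance): in the Kowalski step the chain migrates to the carbon supplied by dibromomethane. C1 of ring A therefore stems from CH2Br2, and the former ester carbon (the ring-alkene CH carbon of limonene) becomes the oxygen-bearing C2. C3 and C4 stem from trichloroethylene, C5 and C6 from ketene.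

Remark 3 (spectator group and aroylation): an ethyl ether at C4 would need a boron or aluminium halide at the end. The two 1,1-disubstituted alkenes and the ortho-phenols (chroman closure onto the isopropenyl group) would not tolerate this, so the cyclobutenone carries a 2-(trimethylsilyl)ethyl group instead. For the same reason the aroyl group is introduced by phenol-directed formylation, aryllithium addition and oxidation, not by Friedel–Crafts acylation.

**Route**

Step 1
Reactants: 1 (4R)-limonene 1,2-oxide (cis/trans mixture)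
Product: 3 (3R)-6-oxo-3-(prop-1-en-2-yl)heptanal, via limonene-1,2-diol 2 (not isolated)
Conditions: H5IO6, THF/H2O, 0 °C to rt
Reagents that add atoms: water, O
Why: Aqueous periodic acid hydrolyses the epoxide to the diol and cleaves the glycol in the same flask (Malaprade cleavage), so both epoxide epimers converge and the stereocentre is untouched.

Step 2
Reactants: 3 (3R)-6-oxo-3-(prop-1-en-2-yl)heptanal
Product: 4 (3R)-6-oxo-3-(prop-1-en-2-yl)heptanoic acid
Conditions: NaClO2, NaH2PO4, 2-methylbut-2-ene, t-BuOH/H2O, 0 °C to rt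
Reagents that add atoms: sodium chlorite, [Na+].[O-]Cl=O
Why: Pinnick oxidation with a chlorine scavenger converts only the aldehyde, sparing the methyl ketone and the isopropenyl group, and the stereocentre beta to the carbonyl cannot epimerise.

Step 3
Reactants: 4 (3R)-6-oxo-3-(prop-1-en-2-yl)heptanoic acid
Product: 5 methyl (3R)-6-oxo-3-(prop-1-en-2-yl)heptanoate
Conditions: MeI, K2CO3, DMF, rt
Reagents that add atoms: iodomethane, CI
Why: Carboxylate SN2 alkylation under mild base is chosen over acidic Fischer esterification so that the isopropenyl group never meets acid.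

Step 4
Reactants: 5 methyl (3R)-6-oxo-3-(prop-1-en-2-yl)heptanoate
Product: 6 methyl (3R)-6-methyl-3-(prop-1-en-2-yl)hept-6-enoate
Conditions: Ph3PCH3Br (slight excess over base), KOt-Bu, THF, 0 °C to rt
Reagents that add atoms: methyltriphenylphosphonium bromide, C[P+](c1ccccc1)(c1ccccc1)c1ccccc1.[Br-]
Why: Wittig methylenation with the non-stabilised ylide attacks the ketone far faster than the ester and installs the C11=C12 methylidene.

Step 5
Reactants: 6 methyl (3R)-6-methyl-3-(prop-1-en-2-yl)hept-6-enoate; 7 dibromomethane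
Product: 10 triisopropyl{[(4R)-7-methyl-4-(prop-1-en-2-yl)oct-7-en-1-ynyl]oxy}silane, via lithium dibromoenolate 8 (not isolated), via lithium ynolate 9 (not isolated)
Conditions: 2,2,6,6-tetramethylpiperidine, n-BuLi, THF, 0 °C; CH2Br2, −78 °C; then 6, −78 °C; then n-BuLi, −78 °C to rt; then i-Pr3SiCl, −78 °C to rt
Reagents that add atoms: chlorotriisopropylsilane, CC(C)[Si](Cl)(C(C)C)C(C)C
Why: Kowalski ester homologation, in which dibromomethyllithium adds to the ester, bromine–lithium exchange on enolate 8 triggers a 1,2-shift of the chain to the carbenoid carbon (future C1 of ring A), and the hindered silyl chloride traps ynolate 9 on oxygen at the former ester carbon (future C2).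

Step 6
Reactants: 11 2-(trimethylsilyl)ethanol
Product: 14 [2-(ethynyloxy)ethyl]trimethylsilane, via dichlorovinyl ether 12 (not isolated), via lithium alkoxyacetylide 13 (not isolated)
Conditions: KH, THF, 0 °C; Cl2C=CHCl, −50 °C to rt; n-BuLi, −78 to −40 °C; H2O
Reagents that add atoms: trichloroethylene, ClC=C(Cl)Cl
Why: One-flask Greene ynol ether synthesis, in which the potassium alkoxide adds to dichloroacetylene generated from trichloroethylene to give 12, and two equivalents of butyllithium effect elimination of HCl and chlorine–lithium exchange to acetylide 13, which is protonated.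

Step 7
Reactants: 14 [2-(ethynyloxy)ethyl]trimethylsilane
Product: 15 3-[2-(trimethylsilyl)ethoxy]cyclobut-2-en-1-one
Conditions: ketene (gas, from acetone pyrolysis), CH2Cl2, 0 °C
Reagents that add atoms: ketene, C=C=O
Why: Thermal [2+2] cycloaddition of ketene with an alkoxyacetylene is the classical entry to 3-alkoxycyclobutenones, the nucleophilic terminal alkyne carbon bonding to the ketene carbonyl carbon.

Step 8
Reactants: 10 triisopropyl{[(4R)-7-methyl-4-(prop-1-en-2-yl)oct-7-en-1-ynyl]oxy}silane; 15 3-[2-(trimethylsilyl)ethoxy]cyclobut-2-en-1-one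
Product: 20 2-[(2R)-5-methyl-2-(prop-1-en-2-yl)hex-5-enyl]-3-(triisopropylsilyloxy)-5-[2-(trimethylsilyl)ethoxy]phenol, via vinylketene 16 (not isolated), via vinylcyclobutenone 17 (not isolated), via dienylketene 18 (not isolated), via cyclohexadienone 19 (not isolated)
Conditions: toluene, 80 °C then 110 °C, sealed tube, slight excess of 10
Reagents that add atoms: none
Why: Thermal 4π electrocyclic opening of 15 gives (1-alkoxyvinyl)ketene 16, whose carbonyl carbon is attacked by the alkyl-bearing carbon of ynol ether 10 in a [2+2] cycloaddition (bonds C1–C6 and C2–C3) to give 17; a second 4π opening to dienylketene 18 and 6π electrocyclisation (bond C5–C6) give dienone 19, which tautomerises to phenol 20. This is the Danheiser benzannulation as practised with triisopropylsiloxyalkynes from Kowalski homologation and 3-substituted cyclobutenones; an alkoxy group at the 3-position of the cyclobutenone is an uncommon but electronically compatible variant. Ring A is closed by a thermal disrotatory 6π electrocyclisation of 18 between the ketene carbon and the terminal CH2, with aromatisation as driving force. No stereocentre is created in 20 (the sp3 ring carbon of 17 is transient), and C8, two bonds from the reacting alkyne, is not involved. The required regiochemistry (chain between OH and OSi, alkoxy group para to the chain) follows from the polarisation of the ynol ether, and chemoselectivity over the two unactivated 1,1-disubstituted alkenes from the much higher nucleophilicity of the siloxyalkyne; a slight excess of 10 limits acylation of 20 by ketene 16.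

Step 9
Reactants: 20 2-[(2R)-5-methyl-2-(prop-1-en-2-yl)hex-5-enyl]-3-(triisopropylsilyloxy)-5-[2-(trimethylsilyl)ethoxy]phenol
Product: 21 2-hydroxy-3-[(2R)-5-methyl-2-(prop-1-en-2-yl)hex-5-enyl]-4-(triisopropylsilyloxy)-6-[2-(trimethylsilyl)ethoxy]benzaldehyde
Conditions: MgCl2, Et3N, (CH2O)n, THF, reflux; aq NH4Cl
Reagents that add atoms: paraformaldehyde (formaldehyde), C=O
Why: Magnesium phenoxide-directed ortho-formylation (Casnati–Skattebøl conditions) delivers formaldehyde only ortho to the free C6 hydroxyl, whose sole open ortho position is C5, in a basic medium that leaves silyl ethers and alkenes alone.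

Step 10
Reactants: 21 2-hydroxy-3-[(2R)-5-methyl-2-(prop-1-en-2-yl)hex-5-enyl]-4-(triisopropylsilyloxy)-6-[2-(trimethylsilyl)ethoxy]benzaldehyde
Product: 22 2-methoxy-3-[(2R)-5-methyl-2-(prop-1-en-2-yl)hex-5-enyl]-4-(triisopropylsilyloxy)-6-[2-(trimethylsilyl)ethoxy]benzaldehyde
Conditions: MeI, K2CO3, acetone, 50 °C
Reagents that add atoms: iodomethane, CI
Why: Williamson methylation of the only free phenol under anhydrous carbonate conditions that aryl triisopropylsilyl ethers tolerate.

Step 11
Reactants: 23 1-phenyl-1H-tetrazole-5-thiol; 24 1-bromo-2-methylpropane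
Product: 25 5-(2-methylpropylsulfanyl)-1-phenyl-1H-tetrazole
Conditions: K2CO3, DMF, 60 °C
Reagents that add atoms: none
Why: SN2 S-alkylation of the soft tetrazolethiolate with a primary bromide.

Step 12
Reactants: 25 5-(2-methylpropylsulfanyl)-1-phenyl-1H-tetrazole
Product: 26 5-(2-methylpropylsulfonyl)-1-phenyl-1H-tetrazole
Conditions: H2O2 (30% aq), (NH4)6Mo7O24·4H2O (cat.), EtOH, rt
Reagents that add atoms: hydrogen peroxide, OO
Why: Molybdate-catalysed peroxide oxidation of the sulfide to the sulfone is the usual preparation of Julia–Kocienski reagents.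

Step 13
Reactants: 22 2-methoxy-3-[(2R)-5-methyl-2-(prop-1-en-2-yl)hex-5-enyl]-4-(triisopropylsilyloxy)-6-[2-(trimethylsilyl)ethoxy]benzaldehyde; 26 5-(2-methylpropylsulfonyl)-1-phenyl-1H-tetrazole
Product: 27 triisopropyl{3-methoxy-2-[(2R)-5-methyl-2-(prop-1-en-2-yl)hex-5-enyl]-4-[(E)-3-methylbut-1-enyl]-5-[2-(trimethylsilyl)ethoxy]phenoxy}silane
Conditions: KN(SiMe3)2, DME, −60 °C; then 22, −60 °C to rt
Reagents that add atoms: none
Why: Julia–Kocienski olefination of the aryl aldehyde with the metallated phenyltetrazolyl sulfone proceeds by addition, Smiles rearrangement and anti elimination of SO2 and tetrazololate, which with a potassium counter-ion in DME should favour the (E)-alkene set in this step.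

Step 14
Reactants: 27 triisopropyl{3-methoxy-2-[(2R)-5-methyl-2-(prop-1-en-2-yl)hex-5-enyl]-4-[(E)-3-methylbut-1-enyl]-5-[2-(trimethylsilyl)ethoxy]phenoxy}silane
Product: 28 3-methoxy-2-[(2R)-5-methyl-2-(prop-1-en-2-yl)hex-5-enyl]-4-[(E)-3-methylbut-1-enyl]-5-[2-(trimethylsilyl)ethoxy]phenol
Conditions: Bu4NF, THF, 0 °C; aq NH4Cl
Reagents that add atoms: none
Why: Fluoride cleaves the aryl triisopropylsilyl ether at 0 °C, whereas the 2-(trimethylsilyl)ethyl ether, which has no activating ortho carbonyl at this stage, needs heat and should survive.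

Step 15
Reactants: 28 3-methoxy-2-[(2R)-5-methyl-2-(prop-1-en-2-yl)hex-5-enyl]-4-[(E)-3-methylbut-1-enyl]-5-[2-(trimethylsilyl)ethoxy]phenol
Product: 29 2-hydroxy-4-methoxy-3-[(2R)-5-methyl-2-(prop-1-en-2-yl)hex-5-enyl]-5-[(E)-3-methylbut-1-enyl]-6-[2-(trimethylsilyl)ethoxy]benzaldehyde
Conditions: MgCl2, Et3N, (CH2O)n, THF, reflux; aq NH4Cl
Reagents that add atoms: paraformaldehyde (formaldehyde), C=O
Why: A second magnesium-directed ortho-formylation (Casnati–Skattebøl conditions), in which the newly freed C2 hydroxyl steers formaldehyde to C3, the only ring CH left, without any boron or aluminium halide or protic acid.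

Step 16
Reactants: 29 2-hydroxy-4-methoxy-3-[(2R)-5-methyl-2-(prop-1-en-2-yl)hex-5-enyl]-5-[(E)-3-methylbut-1-enyl]-6-[2-(trimethylsilyl)ethoxy]benzaldehyde; 30 (3-bromophenoxy)(tert-butyl)dimethylsilane
Product: 32 {2-hydroxy-4-methoxy-3-[(2R)-5-methyl-2-(prop-1-en-2-yl)hex-5-enyl]-5-[(E)-3-methylbut-1-enyl]-6-[2-(trimethylsilyl)ethoxy]phenyl}[3-(tert-butyldimethylsilyloxy)phenyl]methanol (both carbinol epimers), via aryllithium 31 (not isolated)
Conditions: 30, n-BuLi, THF, −78 °C; then 29 (0.45 equiv), −78 to 0 °C; aq NH4Cl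
Reagents that add atoms: none
Why: Bromine–lithium exchange gives aryllithium 31, of which one equivalent deprotonates the phenol and a second undergoes 1,2-addition to the chelated lithium salicylaldehyde, the carbinol configuration being irrelevant because this centre is oxidised next.

Step 17
Reactants: 32 {2-hydroxy-4-methoxy-3-[(2R)-5-methyl-2-(prop-1-en-2-yl)hex-5-enyl]-5-[(E)-3-methylbut-1-enyl]-6-[2-(trimethylsilyl)ethoxy]phenyl}[3-(tert-butyldimethylsilyloxy)phenyl]methanol
Product: 33 {2-hydroxy-4-methoxy-3-[(2R)-5-methyl-2-(prop-1-en-2-yl)hex-5-enyl]-5-[(E)-3-methylbut-1-enyl]-6-[2-(trimethylsilyl)ethoxy]phenyl}[3-(tert-butyldimethylsilyloxy)phenyl]methanone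
Conditions: MnO2 (activated), CH2Cl2, rt
Reagents that add atoms: none
Why: MnO2 oxidises the doubly benzylic, electron-rich carbinol to the diaryl ketone under neutral conditions that should spare the phenol and the three alkenes, and it removes the carbinol stereocentre.

Step 18
Reactants: 33 {2-hydroxy-4-methoxy-3-[(2R)-5-methyl-2-(prop-1-en-2-yl)hex-5-enyl]-5-[(E)-3-methylbut-1-enyl]-6-[2-(trimethylsilyl)ethoxy]phenyl}[3-(tert-butyldimethylsilyloxy)phenyl]methanone
Product: 34 {2,6-dihydroxy-4-methoxy-3-[(2R)-5-methyl-2-(prop-1-en-2-yl)hex-5-enyl]-5-[(E)-3-methylbut-1-enyl]phenyl}(3-hydroxyphenyl)methanone (CNP0208548.1)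
Conditions: Bu4NF, THF, 50 °C, argon; aq NH4Cl
Reagents that add atoms: none
Why: Fluoride removes the tert-butyldimethylsilyl ether and, with gentle heating, triggers beta-elimination of the 2-(trimethylsilyl)ethyl ether as ethene and Me3SiF, helped by the ortho-acyl-stabilised phenoxide leaving group, so both remaining phenols are freed without acid.

**Compound list**

1 | (4R)-limonene 1,2-oxide, (4R)-1-methyl-4-(prop-1-en-2-yl)-7-oxabicyclo[4.1.0]heptane, cis/trans mixture | CC12OC1C[C@@H](CC2)C(C)=C | starting material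
2 | (4R)-1-methyl-4-(prop-1-en-2-yl)cyclohexane-1,2-diol (limonene-1,2-diol, epimer mixture at the two carbinol carbons) | CC1(O)C(O)C[C@@H](CC1)C(C)=C | intermediate
3 | (3R)-6-oxo-3-(prop-1-en-2-yl)heptanal | CC(=O)CC[C@H](CC=O)C(=C)C | intermediate
4 | (3R)-6-oxo-3-(prop-1-en-2-yl)heptanoic acid | CC(=O)CC[C@H](CC(=O)O)C(=C)C | intermediate
5 | methyl (3R)-6-oxo-3-(prop-1-en-2-yl)heptanoate | CC(=O)CC[C@H](CC(=O)OC)C(=C)C | intermediate
6 | methyl (3R)-6-methyl-3-(prop-1-en-2-yl)hept-6-enoate | C=C(C)CC[C@H](CC(=O)OC)C(=C)C | intermediate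
7 | dibromomethane | BrCBr | starting material
8 | lithium (4R)-1,1-dibromo-7-methyl-4-(prop-1-en-2-yl)octa-1,7-dien-2-olate (lithium dibromoenolate) | C=C(C)CC[C@H](CC([O-])=C(Br)Br)C(=C)C.[Li+] | intermediate
9 | lithium (4R)-7-methyl-4-(prop-1-en-2-yl)oct-7-en-1-yn-1-olate (lithium ynolate) | C=C(C)CC[C@H](CC#C[O-])C(=C)C.[Li+] | intermediate
10 | triisopropyl{[(4R)-7-methyl-4-(prop-1-en-2-yl)oct-7-en-1-ynyl]oxy}silane | C=C(C)CC[C@H](CC#CO[Si](C(C)C)(C(C)C)C(C)C)C(=C)C | intermediate
11 | 2-(trimethylsilyl)ethanol | C[Si](C)(C)CCO | starting material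
12 | (E)-{2-[(1,2-dichloroethenyl)oxy]ethyl}trimethylsilane (dichlorovinyl ether) | Cl/C=C(/Cl)OCC[Si](C)(C)C | intermediate
13 | {[2-(trimethylsilyl)ethoxy]ethynyl}lithium (lithium alkoxyacetylide) | [Li]C#COCC[Si](C)(C)C | intermediate
14 | [2-(ethynyloxy)ethyl]trimethylsilane | C#COCC[Si](C)(C)C | intermediate
15 | 3-[2-(trimethylsilyl)ethoxy]cyclobut-2-en-1-one | C[Si](C)(C)CCOC1=CC(=O)C1 | intermediate
16 | 3-[2-(trimethylsilyl)ethoxy]buta-1,3-dien-1-one (vinylketene) | C=C(OCC[Si](C)(C)C)C=C=O | intermediate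
17 | 2-[(2R)-5-methyl-2-(prop-1-en-2-yl)hex-5-enyl]-3-(triisopropylsilyloxy)-4-{1-[2-(trimethylsilyl)ethoxy]ethenyl}cyclobut-2-en-1-one (vinylcyclobutenone, both epimers at the sp3 ring carbon) | C=C(C)CC[C@H](CC1=C(O[Si](C(C)C)(C(C)C)C(C)C)C(C(=C)OCC[Si](C)(C)C)C1=O)C(=C)C | intermediate
18 | (3E)-2-[(2R)-5-methyl-2-(prop-1-en-2-yl)hex-5-enyl]-3-(triisopropylsilyloxy)-5-[2-(trimethylsilyl)ethoxy]hexa-1,3,5-trien-1-one (dienylketene) | C=C(C)CC[C@H](CC(=C=O)/C(O[Si](C(C)C)(C(C)C)C(C)C)=C\C(=C)OCC[Si](C)(C)C)C(=C)C | intermediate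
19 | 2-[(2R)-5-methyl-2-(prop-1-en-2-yl)hex-5-enyl]-3-(triisopropylsilyloxy)-5-[2-(trimethylsilyl)ethoxy]cyclohexa-2,4-dien-1-one (cyclohexadienone) | C=C(C)CC[C@H](CC1=C(O[Si](C(C)C)(C(C)C)C(C)C)C=C(OCC[Si](C)(C)C)CC1=O)C(=C)C | intermediate
20 | 2-[(2R)-5-methyl-2-(prop-1-en-2-yl)hex-5-enyl]-3-(triisopropylsilyloxy)-5-[2-(trimethylsilyl)ethoxy]phenol | C=C(C)CC[C@H](Cc1c(O[Si](C(C)C)(C(C)C)C(C)C)cc(OCC[Si](C)(C)C)cc1O)C(=C)C | intermediate
21 | 2-hydroxy-3-[(2R)-5-methyl-2-(prop-1-en-2-yl)hex-5-enyl]-4-(triisopropylsilyloxy)-6-[2-(trimethylsilyl)ethoxy]benzaldehyde | C=C(C)CC[C@H](Cc1c(O[Si](C(C)C)(C(C)C)C(C)C)cc(OCC[Si](C)(C)C)c(C=O)c1O)C(=C)C | intermediate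
22 | 2-methoxy-3-[(2R)-5-methyl-2-(prop-1-en-2-yl)hex-5-enyl]-4-(triisopropylsilyloxy)-6-[2-(trimethylsilyl)ethoxy]benzaldehyde | C=C(C)CC[C@H](Cc1c(O[Si](C(C)C)(C(C)C)C(C)C)cc(OCC[Si](C)(C)C)c(C=O)c1OC)C(=C)C | intermediate
23 | 1-phenyl-1H-tetrazole-5-thiol | Sc1nnnn1-c1ccccc1 | starting material
24 | 1-bromo-2-methylpropane | CC(C)CBr | starting material
25 | 5-(2-methylpropylsulfanyl)-1-phenyl-1H-tetrazole | CC(C)CSc1nnnn1-c1ccccc1 | intermediate
26 | 5-(2-methylpropylsulfonyl)-1-phenyl-1H-tetrazole | CC(C)CS(=O)(=O)c1nnnn1-c1ccccc1 | intermediate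
27 | triisopropyl{3-methoxy-2-[(2R)-5-methyl-2-(prop-1-en-2-yl)hex-5-enyl]-4-[(E)-3-methylbut-1-enyl]-5-[2-(trimethylsilyl)ethoxy]phenoxy}silane | C=C(C)CC[C@H](Cc1c(O[Si](C(C)C)(C(C)C)C(C)C)cc(OCC[Si](C)(C)C)c(/C=C/C(C)C)c1OC)C(=C)C | intermediate
28 | 3-methoxy-2-[(2R)-5-methyl-2-(prop-1-en-2-yl)hex-5-enyl]-4-[(E)-3-methylbut-1-enyl]-5-[2-(trimethylsilyl)ethoxy]phenol | C=C(C)CC[C@H](Cc1c(O)cc(OCC[Si](C)(C)C)c(/C=C/C(C)C)c1OC)C(=C)C | intermediate
29 | 2-hydroxy-4-methoxy-3-[(2R)-5-methyl-2-(prop-1-en-2-yl)hex-5-enyl]-5-[(E)-3-methylbut-1-enyl]-6-[2-(trimethylsilyl)ethoxy]benzaldehyde | C=C(C)CC[C@H](Cc1c(O)c(C=O)c(OCC[Si](C)(C)C)c(/C=C/C(C)C)c1OC)C(=C)C | intermediate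
30 | (3-bromophenoxy)(tert-butyl)dimethylsilane | CC(C)(C)[Si](C)(C)Oc1cccc(Br)c1 | starting material
31 | [3-(tert-butyldimethylsilyloxy)phenyl]lithium (aryllithium) | [Li]c1cccc(O[Si](C)(C)C(C)(C)C)c1 | intermediate
32 | {2-hydroxy-4-methoxy-3-[(2R)-5-methyl-2-(prop-1-en-2-yl)hex-5-enyl]-5-[(E)-3-methylbut-1-enyl]-6-[2-(trimethylsilyl)ethoxy]phenyl}[3-(tert-butyldimethylsilyloxy)phenyl]methanol (both carbinol epimers) | C=C(C)CC[C@H](Cc1c(O)c(C(O)c2cccc(O[Si](C)(C)C(C)(C)C)c2)c(OCC[Si](C)(C)C)c(/C=C/C(C)C)c1OC)C(=C)C | intermediate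
33 | {2-hydroxy-4-methoxy-3-[(2R)-5-methyl-2-(prop-1-en-2-yl)hex-5-enyl]-5-[(E)-3-methylbut-1-enyl]-6-[2-(trimethylsilyl)ethoxy]phenyl}[3-(tert-butyldimethylsilyloxy)phenyl]methanone | C=C(C)CC[C@H](Cc1c(O)c(C(=O)c2cccc(O[Si](C)(C)C(C)(C)C)c2)c(OCC[Si](C)(C)C)c(/C=C/C(C)C)c1OC)C(=C)C | intermediate
34 | {2,6-dihydroxy-4-methoxy-3-[(2R)-5-methyl-2-(prop-1-en-2-yl)hex-5-enyl]-5-[(E)-3-methylbut-1-enyl]phenyl}(3-hydroxyphenyl)methanone | C=C(C)CC[C@H](Cc1c(O)c(C(=O)c2cccc(O)c2)c(O)c(/C=C/C(C)C)c1OC)C(=C)C | target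

**Step count**

Total step count: 18. Longest linear sequence: 14 steps (steps 1–5, 8–10, 13–18).

**Steps most likely to fail, with fallbacks**

Step 8 (key benzannulation). The alkoxy-stabilised cyclobutenone may open too slowly, or decompose or acylate the product before the cascade is complete. The fallback generates the same vinylketene 16 at room temperature by 1,4-dehydrochlorination instead of electrocyclic opening. It sets out from siloxyalkyne 10, with alcohol 11 as second building block. Base-catalysed conjugate addition of 11 to ethyl but-2-ynoate (catalytic KOt-Bu, THF) should give ethyl (E)-3-[2-(trimethylsilyl)ethoxy]but-2-enoate F1; any transesterified ester converges in the next operation. Saponification (LiOH, THF/H2O) should give (E)-3-[2-(trimethylsilyl)ethoxy]but-2-enoic acid F2, and oxalyl chloride with catalytic DMF the acid chloride (E)-3-[2-(trimethylsilyl)ethoxy]but-2-enoyl chloride F3. Slow addition of F3 to 10 and Et3N in toluene at room temperature should release 16, which 10 traps as 17; warming to 80 °C completes the cascade, and the sequence returns to the route at phenol 20.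

Step 7 (cyclobutenone from ketene). Gaseous ketene may dimerise or polymerise the ynol ether faster than it adds. The fallback uses the more electrophilic dichloroketene. It sets out from ynol ether 14: trichloroacetyl chloride and Zn–Cu couple in Et2O should give 4,4-dichloro-3-[2-(trimethylsilyl)ethoxy]cyclobut-2-en-1-one F4, and reductive dechlorination with zinc dust, AcOH and TMEDA in EtOH at 0 °C returns to the route at cyclobutenone 15.

Step 18 (final unmasking). The fluoride-induced elimination of the silylethyl group may stall, or the warm basic medium may degrade the electron-rich product. The fallback cleaves the C4 ether first by chelation. It sets out from ketone 33: MgBr2·OEt2 in Et2O/CH2Cl2 at room temperature should bind between the ketone oxygen and the ortho ether oxygen, and bromide removes the silylethyl group as ethene and Me3SiBr to give {2,6-dihydroxy-4-methoxy-3-[(2R)-5-methyl-2-(prop-1-en-2-yl)hex-5-enyl]-5-[(E)-3-methylbut-1-enyl]phenyl}[3-(tert-butyldimethylsilyloxy)phenyl]methanone F5. Buffered Bu4NF/AcOH in THF at 0 °C then removes the remaining aryl silyl ether and returns to the route at target 34.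

Further compounds
F1 | step 8 | ethyl (E)-3-[2-(trimethylsilyl)ethoxy]but-2-enoate | CCOC(=O)/C=C(C)/OCC[Si](C)(C)C
F2 | step 8 | (E)-3-[2-(trimethylsilyl)ethoxy]but-2-enoic acid | OC(=O)/C=C(C)/OCC[Si](C)(C)C
F3 | step 8 | (E)-3-[2-(trimethylsilyl)ethoxy]but-2-enoyl chloride | ClC(=O)/C=C(C)/OCC[Si](C)(C)C
F4 | step 7 | 4,4-dichloro-3-[2-(trimethylsilyl)ethoxy]cyclobut-2-en-1-one | C[Si](C)(C)CCOC1=CC(=O)C1(Cl)Cl
F5 | step 18 | {2,6-dihydroxy-4-methoxy-3-[(2R)-5-methyl-2-(prop-1-en-2-yl)hex-5-enyl]-5-[(E)-3-methylbut-1-enyl]phenyl}[3-(tert-butyldimethylsilyloxy)phenyl]methanone | C=C(C)CC[C@H](Cc1c(O)c(C(=O)c2cccc(O[Si](C)(C)C(C)(C)C)c2)c(O)c(/C=C/C(C)C)c1OC)C(=C)C
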